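Fragransin B1 is meso, with a mirror plane through O1 and the midpoint of C3–C4 of the oxolane ring. The route is therefore two-directional: bought meso-2,3-dimethylsuccinic acid supplies C3, C4 and their cis methyl groups, and both syringyl units are attached at once as aryl ketones. The oxolane is closed last, from the open-chain 1,4-diaryl-1,4-diol, by acid-catalysed cyclodehydration through a para-quinone methide. This step exploits that C2 and C5 are both para-hydroxybenzylic carbons on O1: either C–O bond forms reversibly, so in one operation both centres settle trans to the neighbouring methyl by relay from C3 and C4, whatever the carbinol configuration of the precursor.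

Key step: step 5

Assumption: 1 and 3 are bought (3 as the pure meso acid). Diol 9 is drawn as its expected major anti,anti isomer and is carried into step 5 together with any carbinol epimers, which that step should converge.

Step 1
Reactants: 1 4-bromo-2,6-dimethoxyphenol
Product: 2 tert-butyl(4-bromo-2,6-dimethoxyphenoxy)dimethylsilane
Conditions: TBSCl, imidazole, DMF, rt
Reagents that add atoms: tert-butyldimethylsilyl chloride (TBSCl), CC(C)(C)[Si](C)(C)Cl
Why: Imidazole-promoted O-silylation of a phenol, which removes the acidic proton before bromine–lithium exchange and gives an ether that should resist n-BuLi at −78 °C.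

Step 2
Reactants: 3 meso-2,3-dimethylsuccinic acid
Product: 4 (2R,3S)-N1,N4-dimethoxy-N1,N4,2,3-tetramethylbutanediamide (meso bis-Weinreb amide)
Conditions: MeNHOMe·HCl, EDC·HCl, HOBt (cat.), N-methylmorpholine, CH2Cl2, 0 °C to rt
Reagents that add atoms: N,O-dimethylhydroxylamine hydrochloride, CNOC.Cl
Why: Carbodiimide (EDC/HOBt) amide coupling converts both carboxyl groups into Weinreb amides in one two-directional operation, under weakly basic conditions that should not enolise the two bought stereocentres.

Step 3
Reactants: 2 tert-butyl(4-bromo-2,6-dimethoxyphenoxy)dimethylsilane (2.2 equiv), 4 meso bis-Weinreb amide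
Product: 7 (2R,3S)-1,4-bis[4-(tert-butyldimethylsilyloxy)-3,5-dimethoxyphenyl]-2,3-dimethylbutane-1,4-dione (meso), via aryllithium 5 (not isolated), via dilithium bis-hemiaminal adduct 6 (not isolated)
Conditions: 2, n-BuLi, THF, −78 °C; then 4, −78 to −20 °C; sat. aq. NH4Cl, −78 °C
Reagents that add atoms: none
Why: Bromine–lithium exchange followed by a double Weinreb ketone synthesis, in which each amide stays a chelated tetrahedral lithium adduct until the cold quench, so over-addition is blocked and no free ketone meets base, which should preserve the meso cis-dimethyl relationship.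

Step 4
Reactants: 7 meso bis-silyl diketone
Product: 9 (1R,2R,3S,4S)-1,4-bis(4-hydroxy-3,5-dimethoxyphenyl)-2,3-dimethylbutane-1,4-diol (meso; anti,anti), via bis-silyl diol 8 (not isolated)
Conditions: NaBH4, THF–MeOH, 0 °C; then K2CO3, MeOH, rt; aq. NH4Cl
Reagents that add atoms: none
Why: NaBH4 reduction of both aryl ketones should follow the Felkin–Anh model (hydride anti to the branched α-substituent) to give mainly the anti,anti diol, whose two carbinol centres need not be pure because step 5 converges them, and K2CO3 in MeOH then cleaves the phenolic silyl ethers by base-catalysed methanolysis.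

Step 5
Reactants: 9 meso bisphenol diol
Product: 11 fragransin B1, via para-quinone methide 10 (not isolated)
Conditions: CSA (10 mol%), CH2Cl2–MeCN, 0 °C to rt; aq. NaHCO3
Reagents that add atoms: none
Why: CSA protonates one para-hydroxybenzylic carbinol of 9 and water leaves with push from the para-hydroxyl to give para-quinone methide 10 (in equilibrium with its benzylic cation), whose exocyclic carbon is then attacked by the remaining benzylic hydroxyl in an intramolecular oxa-1,6-conjugate addition that rearomatises the arene. The closest known reaction type is the acid-catalysed cyclodehydration of 1,4-diaryl-butane-1,4-diols to 2,5-diaryl-tetrahydrofuran lignans, that is, intramolecular capture of a para-quinone methide by an alcohol. The oxolane closes in the 5-exo-trig mode, since the attacked C=C bond lies outside the new ring. The new centre C2 is controlled by the neighbouring C3: in the reactive conformer C3–H eclipses the quinone methide plane to avoid A(1,3) strain, so the tethered oxygen adds on the face that places the aryl group trans to the C3 methyl, while C5 keeps the configuration of its carbinol and C3 and C4 are untouched. Because each benzylic C–O bond of a para-hydroxyaryl oxolane can re-ionise under the same conditions, carbinol epimers of 9 and any 4,5-cis oxolane formed from them should drain into the most stable 2,3-trans-3,4-cis-4,5-trans isomer, the meso target. The step needs O-closure to outrun Friedel–Crafts closure of a six-membered ring onto the second arene and proton loss from C3 (which would scramble the cis-dimethyl unit); the high effective molarity of the five-membered oxa-closure, catalytic acid and low temperature should secure this.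

Compound list
1 | 4-bromo-2,6-dimethoxyphenol | COc1cc(Br)cc(OC)c1O | starting material
2 | tert-butyl(4-bromo-2,6-dimethoxyphenoxy)dimethylsilane | COc1cc(Br)cc(OC)c1O[Si](C)(C)C(C)(C)C | intermediate
3 | meso-2,3-dimethylsuccinic acid, (2R,3S) | OC(=O)[C@@H](C)[C@@H](C)C(=O)O | starting material
4 | (2R,3S)-N1,N4-dimethoxy-N1,N4,2,3-tetramethylbutanediamide (meso bis-Weinreb amide) | CON(C)C(=O)[C@@H](C)[C@@H](C)C(=O)N(C)OC | intermediate
5 | [4-(tert-butyldimethylsilyloxy)-3,5-dimethoxyphenyl]lithium | [Li]c1cc(OC)c(O[Si](C)(C)C(C)(C)C)c(OC)c1 | intermediate (not isolated)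
6 | dilithium bis-hemiaminal adduct of 4 with two molecules of 5 (2R,3S at the methyl-bearing carbons; hemiaminal carbons undefined) | COc1cc(cc(OC)c1O[Si](C)(C)C(C)(C)C)C(O[Li])(N(C)OC)[C@@H](C)[C@@H](C)C(O[Li])(N(C)OC)c1cc(OC)c(O[Si](C)(C)C(C)(C)C)c(OC)c1 | intermediate (not isolated)
7 | (2R,3S)-1,4-bis[4-(tert-butyldimethylsilyloxy)-3,5-dimethoxyphenyl]-2,3-dimethylbutane-1,4-dione (meso) | COc1cc(cc(OC)c1O[Si](C)(C)C(C)(C)C)C(=O)[C@@H](C)[C@@H](C)C(=O)c1cc(OC)c(O[Si](C)(C)C(C)(C)C)c(OC)c1 | intermediate
8 | (1R,2R,3S,4S)-1,4-bis[4-(tert-butyldimethylsilyloxy)-3,5-dimethoxyphenyl]-2,3-dimethylbutane-1,4-diol (meso; anti,anti) | COc1cc(cc(OC)c1O[Si](C)(C)C(C)(C)C)[C@@H](O)[C@@H](C)[C@@H](C)[C@@H](O)c1cc(OC)c(O[Si](C)(C)C(C)(C)C)c(OC)c1 | intermediate (not isolated)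
9 | (1R,2R,3S,4S)-1,4-bis(4-hydroxy-3,5-dimethoxyphenyl)-2,3-dimethylbutane-1,4-diol (meso; anti,anti; major isomer drawn) | COc1cc(cc(OC)c1O)[C@@H](O)[C@@H](C)[C@@H](C)[C@@H](O)c1cc(OC)c(O)c(OC)c1 | intermediate
10 | 4-[(2R,3R,4R)-4-hydroxy-4-(4-hydroxy-3,5-dimethoxyphenyl)-2,3-dimethylbutylidene]-2,6-dimethoxycyclohexa-2,5-dien-1-one (para-quinone methide; formed as the racemate, one enantiomer drawn, stereocentres as in 9) | COC1=CC(=C[C@@H](C)[C@@H](C)[C@@H](O)c2cc(OC)c(O)c(OC)c2)C=C(OC)C1=O | intermediate (not isolated)
11 | fragransin B1, 4,4'-[(2R,3R,4S,5S)-3,4-dimethyloxolane-2,5-diyl]bis(2,6-dimethoxyphenol) (meso; 2,3-trans, 3,4-cis, 4,5-trans) | COc1cc([C@H]2O[C@@H](c3cc(OC)c(O)c(OC)c3)[C@H](C)[C@@H]2C)cc(OC)c1O | target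

Total step count: 5. Longest linear sequence: 4 steps (steps 2, 3, 4, 5 from 3; equally steps 1, 3, 4, 5 from 1).

Steps most likely to fail

Step 5. Under protic acid the benzylic cation may be diverted into Friedel–Crafts closure onto the second arene, may lose the C3 proton and so scramble the cis-dimethyl unit, or the equilibration of a 4,5-cis isomer may stall. The fallback sets out from 7 and comes back at 11, closing the ring with the phenols still protected and without acid. Reduction of 7 with LiBH(s-Bu)3 in THF at −78 °C should give the silyl-protected diol 8 as a single anti,anti isomer, which is isolated this time. MsCl and Et3N in CH2Cl2 at 0 °C convert one carbinol into the benzylic monomesylate F1, which should ionise under these basic conditions and be closed by the neighbouring hydroxyl (nucleophilic carbinol retained, new centre trans to methyl) to the bis-silyl ether of fragransin B1 F2. TBAF in THF at 0 °C then frees both phenols to give 11.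

Step 3. The strongly basic aryllithium may enolise the amide or stall after the first addition, with loss of the meso relationship. The fallback sets out from 3 and 2 and comes back at 7, making both aryl ketone bonds by base-free acyl cross-coupling. Diacid 3 is converted with thiophenol, DCC and catalytic DMAP in CH2Cl2 into the S,S'-diphenyl bis-thioester F3. Bromide 2 is converted by way of 5 with B(OMe)3 and hydrolytic work-up into the arylboronic acid F4. A twofold Liebeskind–Srogl coupling of F3 with F4 (Pd2(dba)3, tri(2-furyl)phosphine, copper thiophene-2-carboxylate Cu(O2CC4H3S), THF, 50 °C) should then give 7.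

Step 2. Activation of the 1,4-diacid may close it to the cyclic anhydride, leaving mono-amide or epimerised material. The fallback sets out from 3 and comes back at 4, replacing carboxyl activation by ester aminolysis. Fischer esterification (MeOH, cat. H2SO4, reflux) gives dimethyl meso-2,3-dimethylsuccinate F5. Treatment with the magnesium amide made from MeNHOMe·HCl and i-PrMgCl in THF at −20 °C should then give 4.

Further compounds
F1 | step 5 | benzylic monomesylate of diol 8, (1R,2R,3S,4S) | COc1cc(cc(OC)c1O[Si](C)(C)C(C)(C)C)[C@@H](OS(C)(=O)=O)[C@@H](C)[C@@H](C)[C@@H](O)c1cc(OC)c(O[Si](C)(C)C(C)(C)C)c(OC)c1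
F2 | step 5 | (2R,3R,4S,5S)-2,5-bis[4-(tert-butyldimethylsilyloxy)-3,5-dimethoxyphenyl]-3,4-dimethyloxolane (bis-silyl ether of fragransin B1) | COc1cc([C@H]2O[C@@H](c3cc(OC)c(O[Si](C)(C)C(C)(C)C)c(OC)c3)[C@H](C)[C@@H]2C)cc(OC)c1O[Si](C)(C)C(C)(C)C
F3 | step 3 | S,S'-diphenyl (2R,3S)-2,3-dimethylbutanebis(thioate) | O=C(Sc1ccccc1)[C@@H](C)[C@@H](C)C(=O)Sc1ccccc1
F4 | step 3 | [4-(tert-butyldimethylsilyloxy)-3,5-dimethoxyphenyl]boronic acid | COc1cc(B(O)O)cc(OC)c1O[Si](C)(C)C(C)(C)C
F5 | step 2 | dimethyl (2R,3S)-2,3-dimethylbutanedioate | COC(=O)[C@@H](C)[C@@H](C)C(=O)OC
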